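The numbers in the tables are simulated for an exercise; the scatter is artificial.

At early times the substrate leaves and the target lags: after 5.00 min the violet run holds 40.2% of its charge as substrate and 3.7% as target, and the red run holds 39.7% and 3.3%, although their concentrations differ by a factor of 2.96.

| flask | substrate | reagent | remark | time |
|---|---|---|---|---|
| violet | 0.083 M | 0.15 equiv | run made earlier |  |
| red | 0.028 M | 0.15 equiv | run made earlier |  |
| Monday's | 0.055 M | 0.150 equiv |  | 30 min |
| Sunday's | 0.055 M | 0.300 equiv |  | 30 min |
| Friday's | 0.055 M | 0.600 equiv |  | 30 min |
| Wednesday's | 0.055 M | 1.20 equiv |  | 30 min |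

| run | time / min | target / % | substrate / % |
|---|---|---|---|
| violet | 2.50 | 0.7 | 63.4 |
| violet | 5.00 | 3.7 | 40.2 |
| violet | 8.00 | 8.2 | 23.0 |
| violet | 10.0 | 11.3 | 16.2 |
| violet | 12.0 | 13.8 | 11.6 |
| violet | 15.0 | 19.3 | 6.5 |
| violet | 20.0 | 27.1 | 2.5 |
| red | 1.33 | 0.3 | 78.4 |
| red | 2.00 | 0.1 | 69.2 |
| red | 3.00 | 1.8 | 58.0 |
| red | 5.00 | 3.3 | 39.7 |
| red | 8.00 | 7.9 | 23.7 |
| red | 12.0 | 14.5 | 11.8 |
| red | 20.0 | 27.7 | 2.9 |

(readings scatter by 0.3 percentage points)

- a reading or a percentage of target counts all its forms, free or not
- "hardly changes" means that all values lie within two and a half points (for a concentration: within two and a half percent of the largest)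

1. amount of target at the end, in percent of the substrate charged for Monday's, Sunday's, Friday's, Wednesday's, in this order
2. the shape of the row from first to last (falls all the way / falls, then rises / rises all the way / hardly changes / rises, then falls)

I keep a ledger of the substrate charge, in fractions of it, from the violet run. Substrate: it decays with 0.185 min⁻¹, down to 2.5% at 20.0 min. Target: 27.1% at that time. Pool, the part neither reading shows: 70.4% then, and 72.5% at 10.0 min. Between those two times I define the drain constant, the target gained per minute divided by the mean pool, 0.0221 min⁻¹, a half-life of 31.4 min. The substrate decays faster than the pool drains, so from 20.0 min on I neglect the feed and let the pool relax by itself; I take this drain as the rate-limiting step.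

Monday's charges the same 0.150 equiv at a concentration between those two runs, so I estimate its books at 30 min: target 41.1%, substrate 0.394%, pool 58.5%. Both earlier runs charge 0.15 equiv, so no reading shows what more reagent does, and I commit to no figure for Sunday's, Friday's or Wednesday's.

The forecast gives 41%, 69%, 91% and 98%, shape: rises all the way, holding that “rate constants scale with the reagent-to-substrate ratio”. On Monday's its figure and mine coincide; past Monday's, it has figures and I have none.

The flask gives 40.8%, 39.5%, 37.1% and 32.9%, shape: falls all the way.

    substrate → intermediate (k = 0.170 min⁻¹)
    intermediate → target (k = 0.0248 min⁻¹)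
    reagent + intermediate → side product (k = 0.388 M⁻¹ min⁻¹)
    substrate ⇌ dormant form (K = 12.0, k = 0.0119 min⁻¹)
    crystals ⇌ target, rate k5*(cs5 - [target]) while solid is left; crystals form when [target] > cs5 (solubility = 1.40 mM, k = 0.539 min⁻¹)

My drain constant still reads both ends of the row. Over the second half of Monday's, it times the mean of intermediate plus dormant form gives 21 percentage points of target, against 21 points found; on Wednesday's it gives 16 points, against 16 points found. Wednesday's ends with less intermediate than Monday's, 30.7% against 47.9%, and with side product at 29.6% against 4.44%. The run without the step from reagent and intermediate to side product shows what that step does to the row: the change from Monday's to Wednesday's goes from −7.9 points to 0 points.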